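At early times the ochre flask shows 0.2 % of target after 6.00 min, then 7.5 % after 30.0 min.

| setting | ochre | flask |
|---|---|---|
| starting material | 12 mM | 12 mM |
| second substrate | 12 mM | 12.0 mM |
| solid reagent | 9.6 mM | 9.60 mM |
| free catalyst | 6 µM | 6.0 µM |
| impurity | 5.3 µM | 5.3 µM |
| remark | the very flask that is asked about, followed so far |  |

ochre run (percent of the starting material charged)

| time / min | target / % |
|---|---|
| 6.00 | 0.2 |
| 15.0 | 3.2 |
| 20.0 | 3.4 |
| 30.0 | 7.5 |
| 40.0 | 11.6 |
| 50.0 | 14.7 |

(standard deviation of a reading: 0.5 percentage points)

- as a solid, counted per litre of solution: solid reagent
- reactions considered so far: starting material + free catalyst <-> catalyst intermediate A; partner + catalyst intermediate A -> free catalyst + target; second substrate + free catalyst <-> catalyst intermediate B; partner + catalyst intermediate B -> free catalyst + second product; solid reagent <-> partner; free catalyst + impurity -> spent catalyst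
- at the start none of the solid reagent is in solution
- no earlier run changes the charge of second substrate; that part of a forecast is a guess

* apparent order in second substrate when 10 % of the starting material are converted (percent change of the rate of making target for one percent more second substrate charged)

Two amounts are compared here: the charge of free catalyst, c, and the charge of impurity, y. Impurity turns free catalyst into spent catalyst one for one, and in this flask its charge is smaller than the catalyst charge. If the impurity is consumed this way, the surplus is what can turn over:

W = c − y = 0.700 µM

This W is the working catalyst, and it is 11.7 % of the charge.

My own reckoning follows from this. With W, partner and starting material held fixed and both binding steps taken at equilibrium, more second substrate moves working catalyst into catalyst intermediate B and away from catalyst intermediate A, so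

order ≈ −(catalyst intermediate B) / W

The sign is negative, but the ochre run gives no size for this share. The forecast gives an order of −0.4, on the ground that “second substrate acts as a competitor”.

The flask gives −0.15.

    starting material + free catalyst ⇌ catalyst intermediate A (K = 90.3 M⁻¹, k = 14700 M⁻¹ min⁻¹)
    partner + catalyst intermediate A → free catalyst + target (k = 1.17 × 10⁵ M⁻¹ min⁻¹)
    second substrate + free catalyst ⇌ catalyst intermediate B (K = 28.8 M⁻¹, k = 1.04 × 10⁵ M⁻¹ min⁻¹)
    partner + catalyst intermediate B → free catalyst + second product (k = 3560 M⁻¹ min⁻¹)
    solid reagent ⇌ partner, rate k5*(cs5 - [partner]) while solid is left; crystals form when [partner] > cs5 (solubility = 9.00 mM, k = 0.0146 min⁻¹)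
    free catalyst + impurity → spent catalyst (k = 34800 M⁻¹ s⁻¹)

When 10 % of the starting material is converted in this flask, at 0.615 h, spent catalyst is 88.3 % of the catalyst charged and catalyst intermediate B is 2.40 %, which makes catalyst intermediate B 20.6 % of W. That share is smaller than the forecast's size of 0.40 and larger than the flask's size of 0.148.

The numbers in the tables were generated by integration on assumed constants; the scatter is artificial.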